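**Retrosynthetic overview**
1. Flemistrictin D ⇒ remove the C8–OH: late para-hydroxylation (Elbs) of the chelated 5-hydroxychromene ketone, the only free aromatic position.
2. Chromene ⇒ open the pyran at O1–C2 and C4–C4a: formal [3+3] annulation of 2',4'-dihydroxy-6'-methoxydihydrochalcone with prenal.
3. Dihydrochalcone ⇒ cut the aryl–C(=O) bond: Friedel–Crafts acylation of 5-methoxyresorcinol with 3-phenylpropanoic acid.
4. Ring order: both benzene rings are bought; the 2H-pyran is the only ring formed (step 2).

Assumption: the target has no stereocentre and no stereogenic double bond, so it is achiral and "single enantiomer" requires no stereocontrol.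
Assumption: BF3·OEt2 in step 1 serves as the Lewis-acidic reaction medium and is not part of the balanced equation, whose only coproduct is water.

**Step 1**
Reactants: 1 5-methoxybenzene-1,3-diol (5-methoxyresorcinol); 2 3-phenylpropanoic acid
Product: 3 1-(2,4-dihydroxy-6-methoxyphenyl)-3-phenylpropan-1-one (2',4'-dihydroxy-6'-methoxydihydrochalcone)
Conditions: BF3·OEt2 (as solvent), 85 °C, 3 h; H2O work-up; chromatography
Reagents that add atoms: none
Why: Friedel–Crafts C-acylation of a phloroglucinol-type arene by the BF3-activated acid goes mainly to the two equivalent positions para to a free OH (between OH and OMe), giving the chelated o-hydroxyaryl ketone; no stereocentre is formed.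

**Step 2**
Reactants: 3 1-(2,4-dihydroxy-6-methoxyphenyl)-3-phenylpropan-1-one; 4 3-methylbut-2-enal (prenal)
Product: 6 1-(5-hydroxy-7-methoxy-2,2-dimethyl-2H-chromen-6-yl)-3-phenylpropan-1-one, via ortho-quinone methide 5 (not isolated)
Conditions: 4 (1.5 equiv), EDDA (20 mol%), xylene, 140 °C, 12 h
Reagents that add atoms: none
Why: Amine-catalysed Knoevenagel-type condensation of prenal at C3' (between the two hydroxyls), dehydration to the ortho-quinone methide and oxa-6π electrocyclisation through the non-chelated 4'-oxygen give the 2,2-dimethyl-2H-chromene (formal [3+3] annulation) while the 2'-OH stays hydrogen-bonded to the ketone; no stereocentre is formed.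

**Step 3**
Reactants: 6 1-(5-hydroxy-7-methoxy-2,2-dimethyl-2H-chromen-6-yl)-3-phenylpropan-1-one
Product: 8 flemistrictin D = 1-(5,8-dihydroxy-7-methoxy-2,2-dimethyl-2H-chromen-6-yl)-3-phenylpropan-1-one, via chromen-8-yl sulfate 7 (not isolated)
Conditions: K2S2O8 (1.2 equiv), 2 M NaOH, pyridine, 0 °C → rt, 24 h; then 2 M HCl, toluene, 70 °C, 1 h, N2
Reagents that add atoms: potassium peroxydisulfate, [K+].[K+].[O-]S(=O)(=O)OOS(=O)(=O)[O-]
Why: Elbs persulfate oxidation, in which the phenoxide of the 5-OH attacks the peroxide O–O bond through its para carbon C8 (the only unsubstituted ring position) to give the aryl sulfate, whose S–O bond is then cleaved by dilute acid to the hydroquinone; no stereocentre is formed.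

**Compound list**
1 | 5-methoxybenzene-1,3-diol (5-methoxyresorcinol) | COc1cc(O)cc(O)c1 | starting material
2 | 3-phenylpropanoic acid | OC(=O)CCc1ccccc1 | starting material
3 | 1-(2,4-dihydroxy-6-methoxyphenyl)-3-phenylpropan-1-one | COc1cc(O)cc(O)c1C(=O)CCc1ccccc1 | intermediate
4 | 3-methylbut-2-enal (prenal) | CC(C)=CC=O | starting material
5 | (6Z)-5-hydroxy-3-methoxy-6-(3-methylbut-2-en-1-ylidene)-4-(3-phenylpropanoyl)cyclohexa-2,4-dien-1-one | COC1=CC(=O)/C(=C\C=C(C)C)C(O)=C1C(=O)CCc1ccccc1 | intermediate
6 | 1-(5-hydroxy-7-methoxy-2,2-dimethyl-2H-chromen-6-yl)-3-phenylpropan-1-one | COc1cc2c(c(O)c1C(=O)CCc1ccccc1)C=CC(C)(C)O2 | intermediate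
7 | potassium 5-hydroxy-7-methoxy-2,2-dimethyl-6-(3-phenylpropanoyl)-2H-chromen-8-yl sulfate | COc1c(OS(=O)(=O)[O-])c2c(c(O)c1C(=O)CCc1ccccc1)C=CC(C)(C)O2.[K+] | intermediate
8 | flemistrictin D, 1-(5,8-dihydroxy-7-methoxy-2,2-dimethyl-2H-chromen-6-yl)-3-phenylpropan-1-one | COc1c(O)c2c(c(O)c1C(=O)CCc1ccccc1)C=CC(C)(C)O2 | target

**Totals**
Total step count: 3. Longest linear sequence: 3 steps (1 → 3 → 6 → 8).

**Steps most likely to fail** (most risky first; the route has only three steps, so all are covered)

Step 3 (Elbs oxidation). Risks are low conversion, persulfate attack on the chromene double bond, and acid damage to the chromene during sulfate hydrolysis. The fallback sets out from 6 and comes back at 8. Compound 6 is oxidised with Fremy's salt (potassium nitrosodisulfonate, KH2PO4 buffer, aqueous acetone, rt; Teuber oxidation) to the para-quinone 7-methoxy-2,2-dimethyl-6-(3-phenylpropanoyl)-2H-chromene-5,8-dione F7. This is reduced without storage by aqueous Na2S2O4 (EtOAc/H2O, rt, N2) to the hydroquinone 8. This replaces the nucleophilic persulfate hydroxylation and the hot-acid hydrolysis by a radical oxidation and a mild reduction.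

Step 2 (chromene annulation). Risks are condensation at C5' instead of C3' (giving the 7-hydroxy-5-methoxy isomer) and cyclisation through the chelated 2'-oxygen. The fallback sets out from 3 and comes back at 8, reversing the order of oxidation and ring formation so that C5' is blocked before the pyran is built. Elbs oxidation of 3 (K2S2O8, 2 M NaOH, 0 °C → rt) gives potassium 2,4-dihydroxy-6-methoxy-5-(3-phenylpropanoyl)phenyl sulfate F4. Hydrolysis (2 M HCl, 70 °C, N2) gives 1-(3,4,6-trihydroxy-2-methoxyphenyl)-3-phenylpropan-1-one F5. Condensation of F5 with 4 (EDDA 20 mol%, toluene, reflux, argon) can then take place only at the single remaining aromatic CH. It passes through (6Z)-2,5-dihydroxy-3-methoxy-6-(3-methylbut-2-en-1-ylidene)-4-(3-phenylpropanoyl)cyclohexa-2,4-dien-1-one F6 and closes through the 4'-oxygen to 8.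

Step 1 (acylation). Risks are the regioisomer acylated between the two hydroxyls (2',6'-dihydroxy-4'-methoxy) and diacylation, which lower the yield and complicate separation. The fallback sets out from 2 and comes back at 3, using a symmetric arene so that no regiochemical question arises:
- Commercial phloroglucinol (Oc1cc(O)cc(O)c1) is acylated with 2 (BF3·OEt2, 85 °C) to 1-(2,4,6-trihydroxyphenyl)-3-phenylpropan-1-one F1.
- MOMCl (2.2 equiv), iPr2NEt, CH2Cl2, 0 °C caps the two non-chelated hydroxyls to give 1-[2-hydroxy-4,6-bis(methoxymethoxy)phenyl]-3-phenylpropan-1-one F2.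
- MeI, K2CO3, DMF, 40 °C methylates the remaining chelated hydroxyl to give 1-[2-methoxy-4,6-bis(methoxymethoxy)phenyl]-3-phenylpropan-1-one F3.
- 3 M HCl in MeOH, 50 °C removes both MOM groups and delivers 3.

**Further compounds**
F1 | step 1 | 1-(2,4,6-trihydroxyphenyl)-3-phenylpropan-1-one | O=C(CCc1ccccc1)c1c(O)cc(O)cc1O
F2 | step 1 | 1-[2-hydroxy-4,6-bis(methoxymethoxy)phenyl]-3-phenylpropan-1-one | COCOc1cc(O)c(C(=O)CCc2ccccc2)c(OCOC)c1
F3 | step 1 | 1-[2-methoxy-4,6-bis(methoxymethoxy)phenyl]-3-phenylpropan-1-one | COCOc1cc(OC)c(C(=O)CCc2ccccc2)c(OCOC)c1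
F4 | step 2 | potassium 2,4-dihydroxy-6-methoxy-5-(3-phenylpropanoyl)phenyl sulfate | COc1c(OS(=O)(=O)[O-])c(O)cc(O)c1C(=O)CCc1ccccc1.[K+]
F5 | step 2 | 1-(3,4,6-trihydroxy-2-methoxyphenyl)-3-phenylpropan-1-one | COc1c(O)c(O)cc(O)c1C(=O)CCc1ccccc1
F6 | step 2 | (6Z)-2,5-dihydroxy-3-methoxy-6-(3-methylbut-2-en-1-ylidene)-4-(3-phenylpropanoyl)cyclohexa-2,4-dien-1-one | COC1=C(O)C(=O)/C(=C\C=C(C)C)C(O)=C1C(=O)CCc1ccccc1
F7 | step 3 | 7-methoxy-2,2-dimethyl-6-(3-phenylpropanoyl)-2H-chromene-5,8-dione | COC1=C(C(=O)CCc2ccccc2)C(=O)C2=C(OC(C)(C)C=C2)C1=O
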